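## Analysis of the target

The target is a daucane (carotane) sesquiterpenoid ester: a cyclopentane (ring A: C1–C2–C3–C4–C5) trans-fused along C1–C5 to a cycloheptane (ring B: C1–C10–C9–C8–C7–C6–C5), with methyl C15 on the quaternary C1, an isopropyl group (C11–C13) and the 4-hydroxybenzoyloxy group on C4, a free hydroxyl on C6, methyl C14 on C8 and an epoxide across C8–C9; this numbering is used throughout, β is the face that carries C15, and "11,12,13-trinordaucane" is the same skeleton without the isopropyl group. The six stereocentres are (1R,4R,5S,6S,8R,9S): C15 and the C4 oxygen are β, whereas H5, the C6 hydroxyl and the epoxide oxygen are α, so every other centre can in principle be read from the angular methyl group. The sensitive groups are the trisubstituted epoxide (acid), the free phenol, and above all the hindered tertiary ester 1,3 to a free secondary alcohol, where acyl migration from O4 to O6 is downhill. Because C4 and C6 both carry oxygen and flank C5–H, an intermediate with a carbonyl at one of them is an aldol open to elimination or retro-aldol cleavage, and a carbonyl at both is an enolised 1,3-diketone. The hard points are the quaternary C1 at the fusion of a seven-membered ring, the trans ring fusion, the tertiary carbinol C4 wedged between the ring fusion and the isopropyl group, and acylation of the tertiary oxygen while the secondary one stays free. The feature that invites the key move lies in ring B: C5–C6 (H and OH, a hydrated alkene) and C8–C9 (an epoxidised alkene) are two alkene equivalents separated by the single methylene C7, and the ring is completed by the saturated bond from C10 to the quaternary C1. Ring B is therefore a masked cyclohepta-1,4-diene, the signature product of the Cope rearrangement of a cis-divinylcyclopropane built on C6–C7–C8, in which C1–C10 is the bond that forms.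

## Retrosynthetic reasoning

Epoxide (22 to 21). The C8–O and C9–O bonds are cut last, because the epoxide would not survive the Lewis acids, hydrides and acidic fluoride used earlier. The forward reaction has to put oxygen on the α-face of C8=C9; the free C6 hydroxyl of 21, itself α and homoallylic, can direct it there.

Silyl groups (21 to 20). Both O–Si bonds are cut in one operation. The C6 oxygen must be masked while O4 is acylated, since a free secondary hydroxyl would win any acylation. The forward step must be non-basic so that the acyl group stays on O4.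

C4–C11 and O4–acyl (20 to 15 and 18). The tertiary ester cannot be made by selective acylation of a 1,3-diol, so the C4 alkoxide is created by carbonyl addition to ketone 15 and captured at once by acid chloride 18 (from 16). This removes the isopropyl group and the C4 stereocentre together. The forward step must add an isopropyl nucleophile to the α-face of a hindered, enolisable β-silyloxy ketone without enolising it.

C4 carbonyl and C14 (15 to 14, 12, 11). The ketone is carried as its dioxolane and C14 as an ester carbon, so 15 goes back through 14 and 12 to ester 11. These are adjustments of oxidation level only, accepted because the ester is what makes the key step possible and the ketal is what makes the next disconnection clean.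

C5–H and C6–O (11 and 10 to 8). The two stereocentres are removed as a pair by dehydration across C5–C6, which leaves diene 8 with a single stereocentre (C1). The forward hydroboration must choose the α-face of C5=C6 and leave C8=C9 alone; the angular methyl and the ester on C8 are meant to secure these.

Key disconnection (8 to 4 and 6, via 7). The C1–C10 and C7–C8 bonds are cut. Going forward, cyclopropanation of the vinyl group of 4 by the vinylcarbenoid from 6 makes C7–C8 and C6–C8 (cyclopropane 7), and the Cope rearrangement trades C6–C8 for C1–C10. This cut is chosen because it builds all of ring B and the quaternary C1 in one catalytic, enantioselective operation, and places both alkenes exactly where the target has its oxygens. The precursor 4 is achiral, monocyclic and two steps from a commercial bromo enone.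

Fragments (4 to 2, 3 and 1; 6 to 5). Diene 4 comes from vinylation of bromo ketal 2 with 3, and 2 from ketalisation of 1. Diazo ester 6 comes from 5 by diazo transfer.

## Alternatives that were turned down

Alternative 1: The textbook route cuts C8=C9 by ring-closing metathesis, C5–C6 by an aldol and C1–C15 by conjugate addition, with ring A taken from a cyclopentenone. Copper-catalysed asymmetric conjugate methylation of an allyl-substituted cyclopentenone, aldol capture of the enolate by a β,γ-unsaturated aldehyde and silylation would give diene A1; the forward key step is ring closure of A1 with the second-generation Grubbs catalyst to ketone 15. It was turned down although it is short. The configuration at C5, and with it the trans ring fusion, rests on the enolate distinguishing a methyl from an allyl group on the neighbouring quaternary carbon, two groups of nearly equal size. The aldehyde partner is prone to conjugation. The metathesis contributes no stereochemical information, and no step makes more than one ring bond.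

Alternative 2: A Brook-rearrangement-mediated (3+4) annulation makes the same C7–C8 and C1–C10 bonds. The lithium enolate of an acetylcyclopentene adds to an acryloylsilane; silyl migration, closure to a divinylcyclopropanolate and anionic oxy-Cope rearrangement would give A2, with oxygen at C6 and at C8. It was turned down on three grounds. Both partners are achiral and nothing in the sequence can set the absolute configuration at C1. Ring A arrives without the C4 oxygen, because a C4 carbonyl cannot coexist with formation of the methyl ketone enolate, and C4 cannot be activated afterwards. C5 is left to an enolate protonation, and the C8 silyl enol ether still needs triflation and cross-coupling to become the methyl-bearing alkene.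

Alternative 3: A rhodium-catalysed (5+2) cycloaddition cuts C7–C8 and C9–C10 and stores the C1–C10 bond as the cyclopropane of a bicyclo[3.1.0]hexane. Vinylcyclopropane A3 would react with a methyl-substituted terminal alkyne under [Rh(CO)2Cl]2 to give ring B with the C6 enol ether and the C8=C9 alkene in place. It was turned down because the cycloadduct has carbonyl-level oxygen at both C4 and C6 around C5–H, an enolised 1,3-diketone to which an isopropyl nucleophile cannot be added selectively. In addition, neither the orientation of the alkyne nor the choice between the C5–C10 and C5–C1 cyclopropane bonds is under control, and an oxygen substituent on the internal vinyl carbon is not a proven pattern for this cycloaddition.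

Key step: step 4

Assumption: the sense of induction of Rh2(S-DOSP)4 in step 4 is taken from the usual model for donor/acceptor rhodium carbenoids, which predicts cyclopropane 7 as the (1S,2S) isomer; if diene 4 responds in the opposite sense, Rh2(R-DOSP)4 is used instead.

## Route

Step 1
Reactants: 1 2-bromo-3-methylcyclopent-2-en-1-one
Product: 2 6-bromo-7-methyl-1,4-dioxaspiro[4.4]non-6-ene
Conditions: HOCH2CH2OH, p-TsOH (cat.), benzene, reflux, Dean–Stark
Reagents that add atoms: ethane-1,2-diol, OCCO
Why: Acid-catalysed ketalisation with azeotropic removal of water; the double bond cannot migrate because C5 carries no hydrogen. The dioxolane makes the later diene electron-rich, keeps the carbonyl out of the hydroboration and looks the same from both faces of ring A.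

Step 2
Reactants: 2 6-bromo-7-methyl-1,4-dioxaspiro[4.4]non-6-ene; 3 potassium ethenyltrifluoroborate
Product: 4 6-ethenyl-7-methyl-1,4-dioxaspiro[4.4]non-6-ene
Conditions: Pd(dppf)Cl2·CH2Cl2 (5 mol%), Cs2CO3, THF/H2O 9:1, 75 °C
Reagents that add atoms: none
Why: Suzuki–Miyaura cross-coupling of the alkenyl bromide with the vinyl trifluoroborate; no stereocentre is formed. As the ketal, the diene is not an acyl diene and should not dimerise by Diels–Alder reaction as 2-vinyl enones do.

Step 3
Reactants: 5 methyl but-3-enoate
Product: 6 methyl 2-diazobut-3-enoate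
Conditions: 4-acetamidobenzenesulfonyl azide, DBU, MeCN, 0 °C; used at once
Reagents that add atoms: 4-acetamidobenzenesulfonyl azide, CC(=O)Nc1ccc(cc1)S(=O)(=O)N=[N+]=[N-]
Why: Base-mediated diazo transfer to the CH2 group that is both allylic and α to the ester. The vinyldiazoacetate is used immediately because it cyclises slowly to a pyrazole.

Step 4
Reactants: 4 6-ethenyl-7-methyl-1,4-dioxaspiro[4.4]non-6-ene; 6 methyl 2-diazobut-3-enoate
Product: 8 methyl (1R)-4,4-(ethylenedioxy)-11,12,13-trinordauca-5,8-dien-14-oate, via cis-divinylcyclopropane 7 (not isolated)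
Conditions: Rh2(S-DOSP)4 (1 mol%), 2,2-dimethylbutane, −40 °C, slow addition of 6; then toluene, 110 °C
Reagents that add atoms: none
Why: Loss of N2 from 6 at the dirhodium catalyst gives a vinylcarbenoid that adds to the terminal C6=C7 vinyl group of 4, the only unhindered and electron-rich alkene, forming the C7–C8 and C6–C8 bonds with the vinyl group of the carbenoid cis to the dienyl residue (ester trans), as is the rule for donor/acceptor carbenoids. The cis-divinylcyclopropane 7 then undergoes a Cope rearrangement through a boat transition state, breaking C6–C8 and forming C1–C10, driven by release of the cyclopropane strain. The closest known reaction type is the tandem cyclopropanation/Cope rearrangement (formal (4+3) cycloaddition) of vinyldiazoacetates with 1,3-dienes, which has been used to set quaternary carbons. Ring B is closed by this concerted (3,3)-sigmatropic ring expansion and not by a polar cyclisation, so both new alkenes (C5=C6 and C8=C9) are necessarily cis within the seven-membered ring. The two cyclopropane stereocentres are set by the chiral carboxylate ligands of the catalyst; C1, the only stereocentre left in 8, follows from them stereospecifically, because in the boat array C10 can reach only one face of the ring A alkene C1=C5. The step needs chemoselectivity for the vinyl group over the tetrasubstituted ring alkene, the allylic C–H bonds and the ketal oxygens (secured by steric access and by the high cyclopropanation rate of donor/acceptor carbenoids), cis-diastereoselectivity and high enantioselectivity (catalyst). The symmetric dioxolane at C4 gives neither face of ring A an advantage in the Cope step, and the C15 methyl, which is cis to the cyclopropane on the reacting terminus, slows the rearrangement, hence the heating. The ester on C8 is the acceptor the carbenoid needs; it later shields C8=C9 in step 5 and is reduced to the C14 methyl group.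

Step 5
Reactants: 8 methyl (1R)-4,4-(ethylenedioxy)-11,12,13-trinordauca-5,8-dien-14-oate
Product: 10 methyl (1R,5S,6S)-4,4-(ethylenedioxy)-6-hydroxy-11,12,13-trinordauc-8-en-14-oate, via alkylborane 9 (not isolated)
Conditions: BH3·THF, THF, 0 °C to rt; then 30% H2O2, aq. NaOAc, 0 °C to rt
Reagents that add atoms: hydrogen peroxide, OO
Why: Hydroboration–oxidation: boron goes to the less substituted C6 and hydrogen to C5 in a syn addition, so H5 and O6 are set as a pair. Attack on the α-face, opposite the pseudo-axial C15 methyl on the neighbouring quaternary carbon (the pattern of Δ5-steroids, 5α-H and 6α-OH), should give the trans ring fusion and the 6α-hydroxyl. C8=C9 is an enoate and the C4 carbonyl is a ketal, so neither reacts.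

Step 6
Reactants: 10 methyl (1R,5S,6S)-4,4-(ethylenedioxy)-6-hydroxy-11,12,13-trinordauc-8-en-14-oate
Product: 11 methyl (1R,5S,6S)-6-[(tert-butyldimethylsilyl)oxy]-4,4-(ethylenedioxy)-11,12,13-trinordauc-8-en-14-oate
Conditions: t-BuMe2SiOTf, 2,6-lutidine, CH2Cl2, −78 °C
Reagents that add atoms: tert-butyldimethylsilyl trifluoromethanesulfonate, CC(C)(C)[Si](C)(C)OS(=O)(=O)C(F)(F)F
Why: Silylation of the hindered secondary alcohol with the silyl triflate. The silyl ether lets the primary C14 alcohol be activated alone in step 8 and ensures that only the tertiary alkoxide is acylated in step 11.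

Step 7
Reactants: 11 methyl (1R,5S,6S)-6-[(tert-butyldimethylsilyl)oxy]-4,4-(ethylenedioxy)-11,12,13-trinordauc-8-en-14-oate
Product: 12 (1R,5S,6S)-6-[(tert-butyldimethylsilyl)oxy]-4,4-(ethylenedioxy)-11,12,13-trinordauc-8-en-14-ol
Conditions: i-Bu2AlH (2.5 equiv), CH2Cl2, −78 °C; aq. sodium potassium tartrate
Reagents that add atoms: none
Why: 1,2-Reduction of the conjugated ester to the allylic alcohol; ketal and silyl ether are inert at this temperature.

Step 8
Reactants: 12 (1R,5S,6S)-6-[(tert-butyldimethylsilyl)oxy]-4,4-(ethylenedioxy)-11,12,13-trinordauc-8-en-14-ol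
Product: 14 (1R,5S,6S)-6-[(tert-butyldimethylsilyl)oxy]-4,4-(ethylenedioxy)-11,12,13-trinordauc-8-ene, via allylic mesylate 13 (not isolated)
Conditions: MsCl, Et3N, CH2Cl2, −20 °C; then LiEt3BH, THF, 0 °C
Reagents that add atoms: none
Why: Mesylation of the primary allylic alcohol and direct SN2 displacement by the hydride of LiEt3BH turn C14 into the methyl group. Substitution at the unhindered primary carbon should outrun SN2' delivery to C9, so the alkene stays at C8=C9.

Step 9
Reactants: 14 (1R,5S,6S)-6-[(tert-butyldimethylsilyl)oxy]-4,4-(ethylenedioxy)-11,12,13-trinordauc-8-ene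
Product: 15 (1R,5S,6S)-6-[(tert-butyldimethylsilyl)oxy]-11,12,13-trinordauc-8-en-4-one
Conditions: pyridinium p-toluenesulfonate (cat.), acetone/H2O 10:1, 50 °C
Reagents that add atoms: water, O
Why: Mild acid-catalysed ketal hydrolysis; the secondary silyl ether survives, and the mildness limits enolisation at C5, which is now α to the ketone.

Step 10
Reactants: 16 4-hydroxybenzoic acid
Product: 18 4-[(tert-butyldimethylsilyl)oxy]benzoyl chloride, via bis-silyl benzoate 17 (not isolated)
Conditions: t-BuMe2SiCl (2.2 equiv), imidazole, DMF, rt; then (COCl)2, DMF (cat.), CH2Cl2, 0 °C to rt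
Reagents that add atoms: tert-butyldimethylsilyl chloride, CC(C)(C)[Si](C)(C)Cl; oxalyl chloride, ClC(=O)C(Cl)=O
Why: Exhaustive silylation, then conversion of the silyl ester into the acid chloride by oxalyl chloride under neutral conditions; the aryl silyl ether is not touched.

Step 11
Reactants: 15 (1R,5S,6S)-6-[(tert-butyldimethylsilyl)oxy]-11,12,13-trinordauc-8-en-4-one; 18 4-[(tert-butyldimethylsilyl)oxy]benzoyl chloride
Product: 20 (1R,4R,5S,6S)-6-[(tert-butyldimethylsilyl)oxy]dauc-8-en-4-yl 4-[(tert-butyldimethylsilyl)oxy]benzoate, via cerium alkoxide 19 (not isolated)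
Conditions: i-PrLi, CeCl3, THF, −78 °C; then 18, DMAP (cat.), −78 to 0 °C
Reagents that add atoms: isopropyllithium, [Li]C(C)C
Why: Organocerium addition to a hindered, enolisable ketone, which should avoid enolisation and loss of the β-silyloxy group. The reagent should attack C4 from the α-face, because the β-face carries the C15 methyl (1,3 to C4) and the C6 branch on C5, giving the 4β-alkoxide (4R). The alkoxide is acylated in the same flask, so the tertiary ester is formed without a free secondary hydroxyl ever competing.

Step 12
Reactants: 20 (1R,4R,5S,6S)-6-[(tert-butyldimethylsilyl)oxy]dauc-8-en-4-yl 4-[(tert-butyldimethylsilyl)oxy]benzoate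
Product: 21 (1R,4R,5S,6S)-6-hydroxydauc-8-en-4-yl 4-hydroxybenzoate
Conditions: HF·pyridine, pyridine/THF, 0 °C to rt
Reagents that add atoms: none
Why: Acidic fluoride cleaves the aryl and the secondary alkyl silyl ether in one operation; the non-basic medium should prevent acyl migration from O4 to O6.

Step 13
Reactants: 21 (1R,4R,5S,6S)-6-hydroxydauc-8-en-4-yl 4-hydroxybenzoate
Product: 22 (1R,4R,5S,6S,8R,9S)-8,9-epoxy-6-hydroxydaucan-4-yl 4-hydroxybenzoate (CNP0264773.1)
Conditions: VO(acac)2 (5 mol%), t-BuOOH, CH2Cl2, 0 °C to rt
Reagents that add atoms: tert-butyl hydroperoxide, CC(C)(C)OO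
Why: Hydroxyl-directed epoxidation: the vanadium alkoxide of the α-oriented C6 hydroxyl should deliver oxygen to the α-face of the homoallylic C8=C9 bond, the face that is also free of the C15 methyl. This sets C8 (R) and C9 (S); C8=C9 is the only alkene left.

## Compound list

1 | 2-bromo-3-methylcyclopent-2-en-1-one | CC1=C(Br)C(=O)CC1 | starting material
2 | 6-bromo-7-methyl-1,4-dioxaspiro[4.4]non-6-ene | CC1=C(Br)C2(CC1)OCCO2 | intermediate
3 | potassium ethenyltrifluoroborate | C=C[B-](F)(F)F.[K+] | starting material
4 | 6-ethenyl-7-methyl-1,4-dioxaspiro[4.4]non-6-ene | C=CC1=C(C)CCC12OCCO2 | intermediate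
5 | methyl but-3-enoate | C=CCC(=O)OC | starting material
6 | methyl 2-diazobut-3-enoate | C=CC(=[N+]=[N-])C(=O)OC | intermediate
7 | methyl (1S,2S)-1-ethenyl-2-(7-methyl-1,4-dioxaspiro[4.4]non-6-en-6-yl)cyclopropane-1-carboxylate (cis-divinylcyclopropane, not isolated) | COC(=O)[C@]1(C=C)C[C@H]1C1=C(C)CCC12OCCO2 | intermediate
8 | methyl (1R)-4,4-(ethylenedioxy)-11,12,13-trinordauca-5,8-dien-14-oate | C12(OCCO1)CC[C@]3(C)CC=C(C(=O)OC)CC=C32 | intermediate
9 | methyl (1R)-6α-boranyl-4,4-(ethylenedioxy)-5α-H-11,12,13-trinordauc-8-en-14-oate (alkylborane, not isolated) | C12(OCCO1)CC[C@]3(C)CC=C(C(=O)OC)C[C@H](B)[C@H]32 | intermediate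
10 | methyl (1R,5S,6S)-4,4-(ethylenedioxy)-6-hydroxy-11,12,13-trinordauc-8-en-14-oate | C12(OCCO1)CC[C@]3(C)CC=C(C(=O)OC)C[C@H](O)[C@H]32 | intermediate
11 | methyl (1R,5S,6S)-6-[(tert-butyldimethylsilyl)oxy]-4,4-(ethylenedioxy)-11,12,13-trinordauc-8-en-14-oate | C12(OCCO1)CC[C@]3(C)CC=C(C(=O)OC)C[C@H](O[Si](C)(C)C(C)(C)C)[C@H]32 | intermediate
12 | (1R,5S,6S)-6-[(tert-butyldimethylsilyl)oxy]-4,4-(ethylenedioxy)-11,12,13-trinordauc-8-en-14-ol | C12(OCCO1)CC[C@]3(C)CC=C(CO)C[C@H](O[Si](C)(C)C(C)(C)C)[C@H]32 | intermediate
13 | (1R,5S,6S)-6-[(tert-butyldimethylsilyl)oxy]-4,4-(ethylenedioxy)-11,12,13-trinordauc-8-en-14-yl methanesulfonate (not isolated) | C12(OCCO1)CC[C@]3(C)CC=C(COS(C)(=O)=O)C[C@H](O[Si](C)(C)C(C)(C)C)[C@H]32 | intermediate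
14 | (1R,5S,6S)-6-[(tert-butyldimethylsilyl)oxy]-4,4-(ethylenedioxy)-11,12,13-trinordauc-8-ene | C12(OCCO1)CC[C@]3(C)CC=C(C)C[C@H](O[Si](C)(C)C(C)(C)C)[C@H]32 | intermediate
15 | (1R,5S,6S)-6-[(tert-butyldimethylsilyl)oxy]-11,12,13-trinordauc-8-en-4-one | O=C1CC[C@]2(C)CC=C(C)C[C@H](O[Si](C)(C)C(C)(C)C)[C@H]21 | intermediate
16 | 4-hydroxybenzoic acid | OC(=O)c1ccc(O)cc1 | starting material
17 | tert-butyldimethylsilyl 4-[(tert-butyldimethylsilyl)oxy]benzoate (not isolated) | CC(C)(C)[Si](C)(C)OC(=O)c1ccc(O[Si](C)(C)C(C)(C)C)cc1 | intermediate
18 | 4-[(tert-butyldimethylsilyl)oxy]benzoyl chloride | ClC(=O)c1ccc(O[Si](C)(C)C(C)(C)C)cc1 | intermediate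
19 | dichlorocerium (1R,4R,5S,6S)-6-[(tert-butyldimethylsilyl)oxy]dauc-8-en-4-olate (not isolated) | CC(C)[C@]1(O[Ce](Cl)Cl)CC[C@]2(C)CC=C(C)C[C@H](O[Si](C)(C)C(C)(C)C)[C@H]21 | intermediate
20 | (1R,4R,5S,6S)-6-[(tert-butyldimethylsilyl)oxy]dauc-8-en-4-yl 4-[(tert-butyldimethylsilyl)oxy]benzoate | CC(C)[C@]1(OC(=O)c2ccc(O[Si](C)(C)C(C)(C)C)cc2)CC[C@]2(C)CC=C(C)C[C@H](O[Si](C)(C)C(C)(C)C)[C@H]21 | intermediate
21 | (1R,4R,5S,6S)-6-hydroxydauc-8-en-4-yl 4-hydroxybenzoate | CC(C)[C@]1(OC(=O)c2ccc(O)cc2)CC[C@]2(C)CC=C(C)C[C@H](O)[C@H]21 | intermediate
22 | (1R,4R,5S,6S,8R,9S)-8,9-epoxy-6-hydroxydaucan-4-yl 4-hydroxybenzoate | CC(C)[C@]1(OC(=O)c2ccc(O)cc2)CC[C@]2(C)C[C@@H]3O[C@]3(C)C[C@H](O)[C@H]21 | target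

## Step count and least certain steps

Total step count: 13. Steps 3 and 10 prepare the two side components. Longest linear sequence: 11 steps (1, 2, 4, 5, 6, 7, 8, 9, 11, 12, 13).

Step 4 (key step). The most likely failure is incomplete enantioface discrimination in the cyclopropanation, because the alkene substituent is a bulky tetrasubstituted alkenyl ketal and not one of the simple dienes on which the catalyst model rests. A second risk is a 1,5-homodienyl hydrogen shift from C15 in 7 while the slow Cope rearrangement is awaited. The fallback takes the absolute configuration from a covalently bound auxiliary instead of from the catalyst. It sets out from 4, which is combined with (3S)-4,4-dimethyl-2-oxooxolan-3-yl 2-diazobut-3-enoate F1 under achiral Rh2(O2CC7H15)4, followed by the same thermal Cope step. This should give (3S)-4,4-dimethyl-2-oxooxolan-3-yl (1R)-4,4-(ethylenedioxy)-11,12,13-trinordauca-5,8-dien-14-oate F2 as separable diastereomers (the enantiomeric auxiliary is used if the sense is opposite). The pure diastereomer is transesterified with K2CO3 in methanol and comes back to the route at 8.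

Step 5. The most likely failure is addition of borane from the β-face, because ring B folds towards the α-face and the angular methyl may not outweigh that fold; this would give the cis-fused 5β-H, 6β-OH pair. The fallback sets out from 8 and uses the same facial preference in a different sequence. Epoxidation with mCPBA/NaHCO3 (the enoate is inert) gives methyl (1R)-5β,6β-epoxy-4,4-(ethylenedioxy)-11,12,13-trinordauc-8-en-14-oate F3. BF3·OEt2 at −78 °C opens the tertiary C5–O bond and shifts hydride from C6 to C5 on the face opposite the leaving oxygen (Meinwald rearrangement), giving the trans-fused ketone methyl (1R)-4,4-(ethylenedioxy)-6-oxo-5α-H-11,12,13-trinordauc-8-en-14-oate F4. NaBH4 should attack anti to C15 and give the 6β-alcohol methyl (1R)-4,4-(ethylenedioxy)-6β-hydroxy-5α-H-11,12,13-trinordauc-8-en-14-oate F5. Mitsunobu inversion with 4-nitrobenzoic acid gives methyl (1R)-4,4-(ethylenedioxy)-6α-(4-nitrobenzoyloxy)-5α-H-11,12,13-trinordauc-8-en-14-oate F6, and methanolysis (K2CO3, MeOH) comes back to the route at 10.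

Step 11. The most likely failures are enolisation with loss of the β-silyloxy group, or reduction of the ketone by β-hydride transfer from the isopropyl reagent, both in competition with addition; in addition, acylation of the very hindered cerium alkoxide in the same flask may be slow. The fallback sets out from 15 and uses an sp2 nucleophile that has no β-hydrogen to transfer and is less basic. CH2=C(CH3)MgBr with CeCl3 gives the isolated carbinol (1R,5S,6S)-6-[(tert-butyldimethylsilyl)oxy]dauca-8,11-dien-4β-ol F7. Its potassium alkoxide (KN(SiMe3)2, THF) is acylated with 18 to give (1R,5S,6S)-6-[(tert-butyldimethylsilyl)oxy]dauca-8,11-dien-4β-yl 4-[(tert-butyldimethylsilyl)oxy]benzoate F8. Hydrogenation over RhCl(PPh3)3, which should take the 1,1-disubstituted alkene before the trisubstituted ring alkene, comes back to the route at 20.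

Step 13. The most likely failure is that the free phenol competes with the C6 hydroxyl for vanadium, so that the reaction stalls or loses its facial direction; some oxidation of the phenol is also possible. The fallback sets out from 20 and reverses the last two operations, replacing hydroxyl direction by steric control. mCPBA/NaHCO3 epoxidises the silyl-protected alkene on the face opposite C15 to give (1R,4R,5S,6S,8R,9S)-6-[(tert-butyldimethylsilyl)oxy]-8,9-epoxydaucan-4-yl 4-[(tert-butyldimethylsilyl)oxy]benzoate F9. Both silyl groups are then removed with Bu4NF buffered with acetic acid, which spares the epoxide and suppresses acyl migration, and the sequence ends at 22.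

## Further compounds

F1 | step 4 | (3S)-4,4-dimethyl-2-oxooxolan-3-yl 2-diazobut-3-enoate | C=CC(=[N+]=[N-])C(=O)O[C@@H]1C(=O)OCC1(C)C
F2 | step 4 | (3S)-4,4-dimethyl-2-oxooxolan-3-yl (1R)-4,4-(ethylenedioxy)-11,12,13-trinordauca-5,8-dien-14-oate | C12(OCCO1)CC[C@]3(C)CC=C(C(=O)O[C@@H]4C(=O)OCC4(C)C)CC=C32
F3 | step 5 | methyl (1R)-5β,6β-epoxy-4,4-(ethylenedioxy)-11,12,13-trinordauc-8-en-14-oate | C12(OCCO1)CC[C@]3(C)CC=C(C(=O)OC)C[C@H]4O[C@]432
F4 | step 5 | methyl (1R)-4,4-(ethylenedioxy)-6-oxo-5α-H-11,12,13-trinordauc-8-en-14-oate | C12(OCCO1)CC[C@]3(C)CC=C(C(=O)OC)CC(=O)[C@H]32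
F5 | step 5 | methyl (1R)-4,4-(ethylenedioxy)-6β-hydroxy-5α-H-11,12,13-trinordauc-8-en-14-oate | C12(OCCO1)CC[C@]3(C)CC=C(C(=O)OC)C[C@@H](O)[C@H]32
F6 | step 5 | methyl (1R)-4,4-(ethylenedioxy)-6α-(4-nitrobenzoyloxy)-5α-H-11,12,13-trinordauc-8-en-14-oate | C12(OCCO1)CC[C@]3(C)CC=C(C(=O)OC)C[C@H](OC(=O)c4ccc(cc4)[N+](=O)[O-])[C@H]32
F7 | step 11 | (1R,5S,6S)-6-[(tert-butyldimethylsilyl)oxy]dauca-8,11-dien-4β-ol | CC(=C)[C@]1(O)CC[C@]2(C)CC=C(C)C[C@H](O[Si](C)(C)C(C)(C)C)[C@H]21
F8 | step 11 | (1R,5S,6S)-6-[(tert-butyldimethylsilyl)oxy]dauca-8,11-dien-4β-yl 4-[(tert-butyldimethylsilyl)oxy]benzoate | CC(=C)[C@]1(OC(=O)c2ccc(O[Si](C)(C)C(C)(C)C)cc2)CC[C@]2(C)CC=C(C)C[C@H](O[Si](C)(C)C(C)(C)C)[C@H]21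
F9 | step 13 | (1R,4R,5S,6S,8R,9S)-6-[(tert-butyldimethylsilyl)oxy]-8,9-epoxydaucan-4-yl 4-[(tert-butyldimethylsilyl)oxy]benzoate | CC(C)[C@]1(OC(=O)c2ccc(O[Si](C)(C)C(C)(C)C)cc2)CC[C@]2(C)C[C@@H]3O[C@]3(C)C[C@H](O[Si](C)(C)C(C)(C)C)[C@H]21
A1 | alternative 1 | (2S,3R)-2-[(1S)-1-[(tert-butyldimethylsilyl)oxy]-3-methylbut-3-en-1-yl]-3-methyl-3-(prop-2-en-1-yl)cyclopentan-1-one | O=C1CC[C@](C)(CC=C)[C@H]1[C@@H](O[Si](C)(C)C(C)(C)C)CC(C)=C
A2 | alternative 2 | rac-(1R,5S)-8-[(tert-butyldimethylsilyl)oxy]-11,12,13,14-tetranordauc-8-en-6-one (one enantiomer drawn) | C1CC[C@]2(C)CC=C(O[Si](C)(C)C(C)(C)C)CC(=O)[C@H]21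
A3 | alternative 3 | (1S,5R)-1-{1-[(tert-butyldimethylsilyl)oxy]ethenyl}-5-methylbicyclo[3.1.0]hexan-2-one | C=C(O[Si](C)(C)C(C)(C)C)[C@]12C[C@@]1(C)CCC2=O
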